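(The data were generated by integration on assumed constants; noise was put on by code.)

The meeting opened on the constants, which nobody had; on the table lay the alpha run and the recipe for the new flask.

- alpha: substrate 0.10 M; first nucleophile 2.1 equiv; second nucleophile 0.60 equiv; run made earlier
- flask: substrate 0.10 M; first nucleophile 1.05 equiv; second nucleophile 0.600 equiv; time 3.0 d

alpha run (percent of the substrate charged)

| time / h | target / % | other capture product / % | substrate / % |
|---|---|---|---|
| 0.500 | 5 | 0 | 96 |
| 1.33 | 4 | 3 | 88 |
| 2.50 | 11 | 6 | 82 |
| 4.00 | 17 | 7 | 72 |
| 6.00 | 20 | 13 | 65 |
| 8.00 | 26 | 18 | 53 |

(readings scatter by 2 percentage points)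

- ratio of target to other capture product at 25 min
- ratio of target to other capture product at 5.0 h
- ratio of target to other capture product at 3.0 d

- a reading or a percentage of target counts all its forms, free or not

The secretary proposed following one substrate molecule to its fork, where either nucleophile may capture it. He defined the capture ratio (selectivity factor) as the first nucleophile's odds of capture over the second's, molecule for molecule, at equal concentrations. Then the logarithm of the fraction of first nucleophile left, divided by the logarithm of the fraction of second nucleophile left, equals that ratio at any moment. He worked this out from the alpha readings and got 0.410 at 6.00 h and 0.371 at 8.00 h, and he took their mean, 0.390, as a reading. For the flask, he said, the starting odds are this ratio times 1.05 equiv over 0.600 equiv, which gives 0.683. He expected them to climb, since a capture ratio below one means that the second nucleophile loses a larger fraction of its charge than the first.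

The maker of the forecast replied that “the two products look like competitive capture”, but took 0.42 for the ratio, so he started higher than the secretary. He forecast 0.74 (0.52 to 1.05) at 25 min, 0.78 (0.57 to 1.08) at 5.0 h, and 1.08 (0.88 to 1.35) at 3.0 d.

The flask gave 0.763, 0.827 and 1.04, each within the forecast's range.

    substrate → intermediate (k = 0.0800 h⁻¹)
    first nucleophile + intermediate → target (k = 52.4 L mol⁻¹ h⁻¹)
    second nucleophile + intermediate → other capture product (k = 121 L mol⁻¹ h⁻¹)
    intermediate → solvolysis product (k = 0.418 h⁻¹)
    crystals ⇌ target, rate k5*(cs5 - [target]) while solid is left; crystals form when [target] > cs5 (solubility = 2.70 mM, k = 1.59 h⁻¹)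
    intermediate → side product (k = 0.540 h⁻¹)

In the flask, substrate became intermediate with a half-life of 0.36 d while both nucleophiles stood ready, and target drew level with other capture product at 1.21 d. By 3.00 d, substrate was down to 0.315%, with 56.7% of the first nucleophile and 27.0% of the second left; that second figure, taken through the capture ratio, gives 60.0% for the first and a final ratio of 0.959, against 1.04 in the flask. The neighbouring flask with 2.60 equiv of first nucleophile kept 51.3% of its second nucleophile, which gives a ratio of 2.04, and it stood at 2.23.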